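The oxygen on C3 and the CH2–O carbon of the C2 side chain sit cis on the dihydrofuran ring of the benzofuran core, so both can be held in one cis-fused α-methylene-γ-butyrolactone, its C=O being the future acetoxymethyl carbon. Everything rests on cutting that lactone at C2–C3 and at its acyl C–O bond. In one operation a chiral chromium reagent turns an allylic bromide into a γ-aryloxyallylchromium that adds to an ortho formyl group, closing the dihydrofuran ring, setting C2 and C3 and lactonising. The precursor is a flat, achiral methyl (Z)-2-(bromomethyl)-3-aryloxyacrylate carrying an ortho aldehyde, a silyl-protected phenol and a ketal-masked acetyl group.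

Key step: step 10

Assumption: ligand L is (S)-N-[2-(4-isopropyl-4,5-dihydro-1,3-oxazol-2-yl)-6-methylphenyl]methanesulfonamide; which antipode of L leads to Si-face attack on the formyl group is settled in a test run with both antipodes, and that antipode is used.
Handling remark: the electron-rich aryl ketal is acid-labile, so from step 3 on all work-ups are kept at pH 7 or above and silica is deactivated with Et3N.

Step 1
Reactants: 1 1-(2,4-dihydroxyphenyl)ethanone
Product: 2 1-[4-(benzyloxy)-2-hydroxyphenyl]ethanone
Conditions: BnBr, K2CO3, acetone, reflux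
Reagents that add atoms: benzyl bromide, BrCc1ccccc1
Why: Williamson ether synthesis: the 2-OH is tied up in a hydrogen bond to the acetyl carbonyl and is far less nucleophilic, so one equivalent of benzyl bromide should alkylate only the 4-OH.

Step 2
Reactants: 2 1-[4-(benzyloxy)-2-hydroxyphenyl]ethanone
Product: 3 1-[4-(benzyloxy)-2-(triisopropylsilyloxy)phenyl]ethanone
Conditions: iPr3SiCl, imidazole, DMAP (cat.), DMF, 40 °C
Reagents that add atoms: chlorotriisopropylsilane, CC(C)[Si](Cl)(C(C)C)C(C)C
Why: Imidazole-mediated silyl ether formation: with the 4-OH blocked the chelated 2-OH is silylated, and the bulky silyl group is chosen because it withstands base, CrCl2 and iBu2AlH and leaves at the end with fluoride instead of acid.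

Step 3
Reactants: 3 1-[4-(benzyloxy)-2-(triisopropylsilyloxy)phenyl]ethanone
Product: 4 2-[4-(benzyloxy)-2-(triisopropylsilyloxy)phenyl]-2-methyl-1,3-dioxolane
Conditions: Me3SiOCH2CH2OSiMe3, Me3SiOTf (cat.), CH2Cl2, −78 → −20 °C; Et3N quench
Reagents that add atoms: 1,2-bis(trimethylsilyloxy)ethane, C[Si](C)(C)OCCO[Si](C)(C)C
Why: Silyl triflate-catalysed ketalisation with the bis-silyl ether of the diol (Noyori acetalisation): Me3SiOSiMe3 forms irreversibly, so the hindered electron-rich aryl ketone is masked without water or protic acid, and before any aldehyde is present.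

Step 4
Reactants: 4 2-[4-(benzyloxy)-2-(triisopropylsilyloxy)phenyl]-2-methyl-1,3-dioxolane
Product: 5 4-(2-methyl-1,3-dioxolan-2-yl)-3-(triisopropylsilyloxy)phenol
Conditions: H2 (1 atm), Pd/C, EtOAc, Et3N (trace), rt
Reagents that add atoms: none
Why: Hydrogenolysis of the benzyl ether over Pd/C under neutral, amine-buffered conditions frees the 4-OH while the ketal and the aryl silyl ether are inert.

Step 5
Reactants: 5 4-(2-methyl-1,3-dioxolan-2-yl)-3-(triisopropylsilyloxy)phenol
Product: 6 2-hydroxy-5-(2-methyl-1,3-dioxolan-2-yl)-4-(triisopropylsilyloxy)benzaldehyde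
Conditions: MgCl2, Et3N, (CH2O)n, MeCN, reflux; pH 7 phosphate buffer
Reagents that add atoms: paraformaldehyde (as formaldehyde), C=O
Why: Casnati–Skattebøl ortho-formylation: the magnesium phenoxide delivers formaldehyde to an ortho carbon through a six-membered array and a second formaldehyde oxidises the benzylic alkoxide by hydride transfer; the ortho position flanked by the silyloxy group is blocked, so the formyl group should enter para to OSi.

Step 6
Reactants: 7 methyl 2-(bromomethyl)acrylate
Product: 9 methyl (Z)-3-bromo-2-(bromomethyl)acrylate, via tribromo ester 8 (not isolated)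
Conditions: Br2, CH2Cl2, 0 °C → rt; then DBU, 0 °C
Reagents that add atoms: bromine, BrBr
Why: Bromine addition to the acrylate followed by E2 dehydrobromination: both β-carbons of 8 are CH2Br, so only one constitutional isomer can form; the isomer with Br trans to the ester should prevail, and the alkene geometry is not decisive later.

Step 7
Reactants: 9 methyl (Z)-3-bromo-2-(bromomethyl)acrylate
Product: 11 methyl (E)-3-bromo-2-(hydroxymethyl)acrylate, via formate ester 10 (not isolated)
Conditions: HCO2Na, DMF, rt; then MeOH, HCl (cat.), rt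
Reagents that add atoms: sodium formate, [Na+].[O-]C=O
Why: SN2 displacement by carboxylate followed by acid-catalysed transesterification: formate attacks only the allylic CH2Br, since carboxylates do not add to the bromovinyl carbon, and methanolysis frees the alcohol, which masks the allylic position against the phenoxide of step 8.

Step 8
Reactants: 6 2-hydroxy-5-(2-methyl-1,3-dioxolan-2-yl)-4-(triisopropylsilyloxy)benzaldehyde; 11 methyl (E)-3-bromo-2-(hydroxymethyl)acrylate
Product: 12 methyl (E)-3-[2-formyl-4-(2-methyl-1,3-dioxolan-2-yl)-5-(triisopropylsilyloxy)phenoxy]-2-(hydroxymethyl)acrylate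
Conditions: CuI (cat.), N,N-dimethylglycine, Cs2CO3, 1,4-dioxane, 60 °C
Reagents that add atoms: none
Why: Ullmann-type O-vinylation of a phenol with a β-bromoacrylate, backed by addition–elimination at the β-carbon: the phenoxide is far more nucleophilic than the primary alcohol and the coupling should keep the alkene geometry.

Step 9
Reactants: 12 methyl (E)-3-[2-formyl-4-(2-methyl-1,3-dioxolan-2-yl)-5-(triisopropylsilyloxy)phenoxy]-2-(hydroxymethyl)acrylate
Product: 14 methyl (Z)-2-(bromomethyl)-3-[2-formyl-4-(2-methyl-1,3-dioxolan-2-yl)-5-(triisopropylsilyloxy)phenoxy]acrylate, via allylic mesylate 13 (not isolated)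
Conditions: Ms2O, 2,6-lutidine, CH2Cl2, −20 °C; then LiBr, THF, 0 °C → rt
Reagents that add atoms: lithium bromide, [Li+].[Br-]; methanesulfonic anhydride, CS(=O)(=O)OS(C)(=O)=O (mesyl group only in 13)
Why: Sulfonate formation followed by Finkelstein-type SN2 displacement with bromide: the sequence is purely ionic, so the formyl C–H (which would not survive a radical allylic bromination), the ketal and the silyl ether are untouched.

Step 10
Reactants: 14 methyl (Z)-2-(bromomethyl)-3-[2-formyl-4-(2-methyl-1,3-dioxolan-2-yl)-5-(triisopropylsilyloxy)phenoxy]acrylate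
Product: 17 (3aR,8bR)-3-methylidene-7-(2-methyl-1,3-dioxolan-2-yl)-6-(triisopropylsilyloxy)-3a,8b-dihydro-2H-furo[3,2-b][1]benzofuran-2-one, via allylchromium species 15 (not isolated), via chromium alkoxide 16 (not isolated)
Conditions: CrCl2, ligand L, 1,8-bis(dimethylamino)naphthalene, THF, rt; then 14, 0 °C → rt; aq. NaHCO3/potassium sodium tartrate
Reagents that add atoms: none
Why: Proposed new method: two equivalents of CrCl2 (divalent chromium) reduce the allylic C–Br bond to the ligand-bound allylchromium 15 (trivalent chromium), which adds through its aryloxy-bearing γ-carbon to the ortho formyl group in a chair-like six-membered transition state, and the chromium alkoxide 16 so formed acylates on the neighbouring methyl ester. The closest known reaction type is the Nozaki–Hiyama-type addition of 2-(alkoxycarbonyl)allyl bromides to aldehydes with lactonisation, known also in ligand-controlled enantioselective form, together with the aldehyde addition of γ-alkoxyallylchromium reagents; the intramolecular γ-aryloxy variant is the untested extension. The dihydrofuran ring closes by 5-exo-trig attack of C2 on the formyl carbon and the lactone ring by 5-exo-trig acyl substitution. C2 and C3 arise together: the chair fused to the forming five-membered ring admits only the cis arrangement, which the cis-only lactonisation then locks, and the chiral ligand on chromium directs C2 to the Si face of the formyl group, giving (2R,3R) in benzofuran numbering. The step needs aldehyde chemoselectivity and γ-regioselectivity, secured by the ketal on the ketone, by an ester that can react only after the C–C bond is made, and by the fact that α-attack would require a seven-membered ring; the alkene geometry of 14 is not critical because the allylchromium equilibrates by 1,3-shift of the metal.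

Step 11
Reactants: 17 (3aR,8bR)-3-methylidene-7-(2-methyl-1,3-dioxolan-2-yl)-6-(triisopropylsilyloxy)-3a,8b-dihydro-2H-furo[3,2-b][1]benzofuran-2-one
Product: 18 (2R,3R)-2-(3-hydroxyprop-1-en-2-yl)-5-(2-methyl-1,3-dioxolan-2-yl)-6-(triisopropylsilyloxy)-2,3-dihydro-1-benzofuran-3-ol
Conditions: iBu2AlH, CH2Cl2, −78 → −20 °C; aq. potassium sodium tartrate
Reagents that add atoms: none
Why: Hydride reduction of the lactone by iBu2AlH through the lactol to the ring-opened allylic alcohol (1,2-reduction only): both stereocentres are untouched and the ketone is shielded as the ketal.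

Step 12
Reactants: 18 (2R,3R)-2-(3-hydroxyprop-1-en-2-yl)-5-(2-methyl-1,3-dioxolan-2-yl)-6-(triisopropylsilyloxy)-2,3-dihydro-1-benzofuran-3-ol
Product: 19 2-[(2R,3R)-3-hydroxy-5-(2-methyl-1,3-dioxolan-2-yl)-6-(triisopropylsilyloxy)-2,3-dihydro-1-benzofuran-2-yl]prop-2-en-1-yl acetate
Conditions: AcCl, 2,4,6-collidine, CH2Cl2, −78 °C
Reagents that add atoms: acetyl chloride, CC(Cl)=O
Why: Selective O-acylation with acetyl chloride and collidine at low temperature: the unhindered primary allylic alcohol reacts much faster than the secondary benzylic alcohol flanked by the cis C2 substituent.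

Step 13
Reactants: 19 2-[(2R,3R)-3-hydroxy-5-(2-methyl-1,3-dioxolan-2-yl)-6-(triisopropylsilyloxy)-2,3-dihydro-1-benzofuran-2-yl]prop-2-en-1-yl acetate; 20 angelic acid [(Z)-2-methylbut-2-enoic acid]
Product: 22 (2R,3R)-2-[3-(acetyloxy)prop-1-en-2-yl]-5-(2-methyl-1,3-dioxolan-2-yl)-6-(triisopropylsilyloxy)-2,3-dihydro-1-benzofuran-3-yl (Z)-2-methylbut-2-enoate, via mixed anhydride 21 (not isolated)
Conditions: 20, 2,4,6-Cl3C6H2COCl, Et3N, toluene, rt; then 19, 75 °C
Reagents that add atoms: 2,4,6-trichlorobenzoyl chloride, O=C(Cl)c1c(Cl)cc(Cl)cc1Cl (aroyl group only in 21)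
Why: Yamaguchi-type esterification through the mixed anhydride without a nucleophilic catalyst: acyl transfer under these conditions is known to preserve the Z geometry of angelates, and C3 keeps its configuration because its C–O bond is not broken.

Step 14
Reactants: 22 (2R,3R)-2-[3-(acetyloxy)prop-1-en-2-yl]-5-(2-methyl-1,3-dioxolan-2-yl)-6-(triisopropylsilyloxy)-2,3-dihydro-1-benzofuran-3-yl (Z)-2-methylbut-2-enoate
Product: 24 (2R,3R)-5-acetyl-2-[3-(acetyloxy)prop-1-en-2-yl]-6-hydroxy-2,3-dihydro-1-benzofuran-3-yl (Z)-2-methylbut-2-enoate, via silyl ether ketone 23 (not isolated)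
Conditions: PPTS, acetone–H2O, rt; then Bu4NF, AcOH, THF, 0 °C
Reagents that add atoms: water, O
Why: Acetal hydrolysis followed by fluoride desilylation: the mild pyridinium acid removes the ketal first, which switches on the electron-withdrawing acetyl group and so protects the benzylic C3 ester against ionisation, and acetic acid-buffered Bu4NF then cleaves the aryl silyl ether without acyl migration.

Compound list
1 | 1-(2,4-dihydroxyphenyl)ethanone | CC(=O)c1ccc(O)cc1O | starting material
2 | 1-[4-(benzyloxy)-2-hydroxyphenyl]ethanone | CC(=O)c1ccc(OCc2ccccc2)cc1O | intermediate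
3 | 1-[4-(benzyloxy)-2-(triisopropylsilyloxy)phenyl]ethanone | CC(=O)c1ccc(OCc2ccccc2)cc1O[Si](C(C)C)(C(C)C)C(C)C | intermediate
4 | 2-[4-(benzyloxy)-2-(triisopropylsilyloxy)phenyl]-2-methyl-1,3-dioxolane | CC1(c2ccc(OCc3ccccc3)cc2O[Si](C(C)C)(C(C)C)C(C)C)OCCO1 | intermediate
5 | 4-(2-methyl-1,3-dioxolan-2-yl)-3-(triisopropylsilyloxy)phenol | CC1(c2ccc(O)cc2O[Si](C(C)C)(C(C)C)C(C)C)OCCO1 | intermediate
6 | 2-hydroxy-5-(2-methyl-1,3-dioxolan-2-yl)-4-(triisopropylsilyloxy)benzaldehyde | CC1(c2cc(C=O)c(O)cc2O[Si](C(C)C)(C(C)C)C(C)C)OCCO1 | intermediate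
7 | methyl 2-(bromomethyl)acrylate | C=C(CBr)C(=O)OC | starting material
8 | methyl 2,3-dibromo-2-(bromomethyl)propanoate (tribromo ester, not isolated) | COC(=O)C(Br)(CBr)CBr | intermediate
9 | methyl (Z)-3-bromo-2-(bromomethyl)acrylate | COC(=O)/C(CBr)=C/Br | intermediate
10 | methyl (E)-3-bromo-2-[(formyloxy)methyl]acrylate (formate ester, not isolated) | COC(=O)/C(COC=O)=C/Br | intermediate
11 | methyl (E)-3-bromo-2-(hydroxymethyl)acrylate | COC(=O)/C(CO)=C/Br | intermediate
12 | methyl (E)-3-[2-formyl-4-(2-methyl-1,3-dioxolan-2-yl)-5-(triisopropylsilyloxy)phenoxy]-2-(hydroxymethyl)acrylate | COC(=O)/C(CO)=C/Oc1cc(O[Si](C(C)C)(C(C)C)C(C)C)c(C2(C)OCCO2)cc1C=O | intermediate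
13 | methyl (E)-3-[2-formyl-4-(2-methyl-1,3-dioxolan-2-yl)-5-(triisopropylsilyloxy)phenoxy]-2-[(methylsulfonyloxy)methyl]acrylate (allylic mesylate, not isolated) | COC(=O)/C(COS(C)(=O)=O)=C/Oc1cc(O[Si](C(C)C)(C(C)C)C(C)C)c(C2(C)OCCO2)cc1C=O | intermediate
14 | methyl (Z)-2-(bromomethyl)-3-[2-formyl-4-(2-methyl-1,3-dioxolan-2-yl)-5-(triisopropylsilyloxy)phenoxy]acrylate (precursor of the key step) | COC(=O)/C(CBr)=C/Oc1cc(O[Si](C(C)C)(C(C)C)C(C)C)c(C2(C)OCCO2)cc1C=O | intermediate
15 | methyl (Z)-2-[(dichlorochromio)methyl]-3-[2-formyl-4-(2-methyl-1,3-dioxolan-2-yl)-5-(triisopropylsilyloxy)phenoxy]acrylate (allylchromium species, trivalent chromium, ligand on Cr not drawn, not isolated) | COC(=O)/C(C[Cr](Cl)Cl)=C/Oc1cc(O[Si](C(C)C)(C(C)C)C(C)C)c(C2(C)OCCO2)cc1C=O | intermediate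
16 | dichlorochromium alkoxide of methyl 2-[(2R,3R)-3-hydroxy-5-(2-methyl-1,3-dioxolan-2-yl)-6-(triisopropylsilyloxy)-2,3-dihydro-1-benzofuran-2-yl]acrylate (trivalent chromium, ligand not drawn, not isolated) | C=C(C(=O)OC)[C@H]1Oc2cc(O[Si](C(C)C)(C(C)C)C(C)C)c(C3(C)OCCO3)cc2[C@H]1O[Cr](Cl)Cl | intermediate
17 | (3aR,8bR)-3-methylidene-7-(2-methyl-1,3-dioxolan-2-yl)-6-(triisopropylsilyloxy)-3a,8b-dihydro-2H-furo[3,2-b][1]benzofuran-2-one (cis-fused lactone; C2 and C3 of the dihydrobenzofuran both R) | C=C1[C@H]2Oc3cc(O[Si](C(C)C)(C(C)C)C(C)C)c(C4(C)OCCO4)cc3[C@H]2OC1=O | intermediate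
18 | (2R,3R)-2-(3-hydroxyprop-1-en-2-yl)-5-(2-methyl-1,3-dioxolan-2-yl)-6-(triisopropylsilyloxy)-2,3-dihydro-1-benzofuran-3-ol | C=C(CO)[C@H]1Oc2cc(O[Si](C(C)C)(C(C)C)C(C)C)c(C3(C)OCCO3)cc2[C@H]1O | intermediate
19 | 2-[(2R,3R)-3-hydroxy-5-(2-methyl-1,3-dioxolan-2-yl)-6-(triisopropylsilyloxy)-2,3-dihydro-1-benzofuran-2-yl]prop-2-en-1-yl acetate | C=C(COC(C)=O)[C@H]1Oc2cc(O[Si](C(C)C)(C(C)C)C(C)C)c(C3(C)OCCO3)cc2[C@H]1O | intermediate
20 | angelic acid, (Z)-2-methylbut-2-enoic acid | C/C=C(/C)C(=O)O | starting material
21 | (Z)-2-methylbut-2-enoic 2,4,6-trichlorobenzoic anhydride (mixed anhydride, not isolated) | C/C=C(/C)C(=O)OC(=O)c1c(Cl)cc(Cl)cc1Cl | intermediate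
22 | (2R,3R)-2-[3-(acetyloxy)prop-1-en-2-yl]-5-(2-methyl-1,3-dioxolan-2-yl)-6-(triisopropylsilyloxy)-2,3-dihydro-1-benzofuran-3-yl (Z)-2-methylbut-2-enoate | C=C(COC(C)=O)[C@H]1Oc2cc(O[Si](C(C)C)(C(C)C)C(C)C)c(C3(C)OCCO3)cc2[C@H]1OC(=O)/C(C)=C\C | intermediate
23 | (2R,3R)-5-acetyl-2-[3-(acetyloxy)prop-1-en-2-yl]-6-(triisopropylsilyloxy)-2,3-dihydro-1-benzofuran-3-yl (Z)-2-methylbut-2-enoate (silyl ether ketone, not isolated) | C=C(COC(C)=O)[C@H]1Oc2cc(O[Si](C(C)C)(C(C)C)C(C)C)c(C(C)=O)cc2[C@H]1OC(=O)/C(C)=C\C | intermediate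
24 | (2R,3R)-5-acetyl-2-[3-(acetyloxy)prop-1-en-2-yl]-6-hydroxy-2,3-dihydro-1-benzofuran-3-yl (Z)-2-methylbut-2-enoate (CNP0323250.1) | C=C(COC(C)=O)[C@H]1Oc2cc(O)c(C(C)=O)cc2[C@H]1OC(=O)/C(C)=C\C | target

Total step count: 14
Longest linear sequence: 12 steps (steps 1–5 and 8–14; steps 6 and 7 make the side-chain reagent)

Steps most likely to fail

First, step 10, the one that carries the label. The ligand-bound allylchromium may discriminate poorly between the two faces of the formyl group, or it may be protonated or dimerise before it cyclises. The fallback uses known chemistry, sets out from 14 and comes back at 17. Compound 14 would be cyclised without chiral control by Barbier-type 2-(alkoxycarbonyl)allylation with lactonisation, using Zn dust in THF with an aqueous NH4Cl/NH3 buffer at pH 8; this is the standard racemic entry to α-methylene-γ-butyrolactones. It should give the cis-lactone as the racemate, that is 17 together with its mirror image, the (3aS,8bS)-lactone F1. Preparative chromatography on a chiral stationary phase would then deliver 17.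

Second, step 14. While the ketal is being hydrolysed, the still electron-rich ring can assist ionisation of the benzylic C3–O bond, so that angelic acid is lost and the ring aromatises to the benzofuran. The fallback sets out from 19 and comes back at 23. The ketal would be hydrolysed one stage earlier, on 19 (PPTS, acetone–H2O), where C3 carries the poorer leaving group, to give the hydroxy ketone F3. F3 would then be esterified with mixed anhydride 21 as in step 13 to give 23, now isolated, and only the buffered fluoride treatment of step 14 would remain.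

Third, step 13. The Z-enoate may isomerise to the E-isomer during acyl transfer, and acylation of the hindered cis-alcohol may be slow enough for elimination to compete. The fallback sets out from 19 and comes back at 22; it builds the Z-alkene on the ester instead of carrying it through the acylation. Compound 19 would be esterified with 2-[bis(2,2,2-trifluoroethoxy)phosphoryl]propanoic acid (DCC, DMAP, CH2Cl2) to the phosphonate ester F2. Still–Gennari olefination of F2 with acetaldehyde (KN(SiMe3)2, 18-crown-6, THF, −78 °C) should then give the Z-configured 2-methylbut-2-enoate 22.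

Further compounds
F1 | step 10 | (3aS,8bS)-3-methylidene-7-(2-methyl-1,3-dioxolan-2-yl)-6-(triisopropylsilyloxy)-3a,8b-dihydro-2H-furo[3,2-b][1]benzofuran-2-one (mirror image of 17) | C=C1[C@@H]2Oc3cc(O[Si](C(C)C)(C(C)C)C(C)C)c(C4(C)OCCO4)cc3[C@@H]2OC1=O
F2 | step 13 | (2R,3R)-2-[3-(acetyloxy)prop-1-en-2-yl]-5-(2-methyl-1,3-dioxolan-2-yl)-6-(triisopropylsilyloxy)-2,3-dihydro-1-benzofuran-3-yl 2-[bis(2,2,2-trifluoroethoxy)phosphoryl]propanoate (both epimers at the phosphonate carbon) | C=C(COC(C)=O)[C@H]1Oc2cc(O[Si](C(C)C)(C(C)C)C(C)C)c(C3(C)OCCO3)cc2[C@H]1OC(=O)C(C)P(=O)(OCC(F)(F)F)OCC(F)(F)F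
F3 | step 14 | 2-[(2R,3R)-5-acetyl-3-hydroxy-6-(triisopropylsilyloxy)-2,3-dihydro-1-benzofuran-2-yl]prop-2-en-1-yl acetate | C=C(COC(C)=O)[C@H]1Oc2cc(O[Si](C(C)C)(C(C)C)C(C)C)c(C(C)=O)cc2[C@H]1O
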